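The cyclohexanone (C1 quaternary carbinol, C2 and C4 carbinols, C3 benzoate, C5 methylene, C6 ketone) is disconnected into a diene C6–C1–C2–C3 and a dienophile C4–C5. An amine-catalysed Diels–Alder reaction of an acyclic 1,4-diacyloxy-2-(benzoyloxymethyl)butadiene, made from 2-butyne-1,4-diol, with ethyl vinyl ketone forms C3–C4 and C5–C6 at once. It exploits the 1,4-relation of the C6 and C3 oxygens, which sit on the diene termini, sets the cis C3/C4 pair and the absolute configuration, and leaves the C1=C2 alkene for the cis-diol. The propanoyl group at C4 later becomes the hydroxyl by Baeyer–Villiger oxidation, the C6 acetate the ketone.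

Key step: step 4

Assumption: the ring numbering above is used for all intermediates, and the ketone-type imidazolidinone catalyst is taken to shield the same face of the iminium ion as the parent aldehyde catalyst of the same configuration.

Step 1
Reactants: 1 2-butyne-1,4-diol
Product: 2 but-2-yne-1,4-diyl dibenzoate
Conditions: BzCl (2.2 equiv), pyridine, DMAP (cat.), CH2Cl2, 0 °C to rt
Reagents that add atoms: benzoyl chloride, O=C(Cl)c1ccccc1
Why: Pyridine-mediated nucleophilic acyl substitution esterifies both primary hydroxyls and creates no stereocenter.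

Step 2
Reactants: 2 but-2-yne-1,4-diyl dibenzoate
Product: 3 (2E)-2-formylbut-2-ene-1,4-diyl dibenzoate
Conditions: Rh(acac)(CO)2 (2 mol%), BIPHEPHOS (4 mol%), CO/H2 (1:1, 5 bar), toluene, 40 °C
Reagents that add atoms: carbon monoxide, [C-]#[O+]
Why: Rhodium-catalysed hydroformylation of a symmetrical internal alkyne adds H and CHO syn, so only one regioisomer is possible and the E enal should result.

Step 3
Reactants: 3 (2E)-2-formylbut-2-ene-1,4-diyl dibenzoate
Product: 4 (1E,3Z)-4-acetoxy-3-[(benzoyloxy)methyl]buta-1,3-dien-1-yl benzoate (both acyloxy groups on the outside of the s-cis diene)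
Conditions: Ac2O (3 equiv), Et3N (2 equiv), DMAP (0.1 equiv), CH2Cl2, 0 °C to rt
Reagents that add atoms: acetic anhydride, CC(=O)OC(C)=O
Why: Dienol ester formation by γ-deprotonation at C3 and O-acetylation, in which the s-trans enal places the acetoxy group outside at C6 and allylic 1,3-strain with the C1 CH2OBz group places the benzoate outside at C3.

Step 4
Reactants: 4 (1E,3Z)-4-acetoxy-3-[(benzoyloxy)methyl]buta-1,3-dien-1-yl benzoate, 5 pent-1-en-3-one (ethyl vinyl ketone)
Product: 6 [(3S,4R,6S)-6-acetoxy-3-(benzoyloxy)-4-propanoylcyclohex-1-en-1-yl]methyl benzoate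
Conditions: (2S,5S)-5-benzyl-3-methyl-2-(5-methylfuran-2-yl)imidazolidin-4-one·HClO4 (20 mol%), EtOH, 0 °C to rt
Reagents that add atoms: none
Why: The amine condenses with 5 to an α,β-unsaturated iminium ion whose lowered LUMO engages diene 4 in an asynchronous but concerted [4+2] cycloaddition, the closest known type being the imidazolidinone-catalysed Diels–Alder reaction of simple enones with 1-oxygenated butadienes. The six-membered ring is closed intermolecularly in the [4+2] mode, suprafacially on both partners, with C5–C6 forming ahead of C3–C4. C3 and C6 become cis because both acyloxy groups sit outside on the s-cis diene, and C4 becomes cis to C3 through the endo transition state. The absolute configuration (4R, hence 3S and 6S) comes from the catalyst, whose benzyl and cis furyl groups cover one face of the iminium vinyl group so that the diene adds to the open face. The step needs para regioselectivity (C4 bonded to C3, not C6): the two acyloxy termini nearly cancel, so the C1 CH2OBz group decides, because bonding of C6 to the iminium β-carbon leaves positive charge on an allyl unit that is tertiary at C1 and acyloxy-stabilised at C3, and the bulkier dienophile carbon meets the less hindered terminus C3.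

Step 5
Reactants: 6 [(3S,4R,6S)-6-acetoxy-3-(benzoyloxy)-4-propanoylcyclohex-1-en-1-yl]methyl benzoate
Product: 7 [(3S,4R,6S)-6-acetoxy-3-(benzoyloxy)-4-(propanoyloxy)cyclohex-1-en-1-yl]methyl benzoate
Conditions: mCPBA (3 equiv), CH2Cl2, 0 °C to rt
Reagents that add atoms: mCPBA, OOC(=O)c1cccc(Cl)c1
Why: Baeyer–Villiger oxidation in which the secondary ring carbon C4 should migrate in preference to the primary ethyl group with retention at C4, while the C1=C2 alkene, deactivated by three allylic acyloxy groups, should resist epoxidation.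

Step 6
Reactants: 7 [(3S,4R,6S)-6-acetoxy-3-(benzoyloxy)-4-(propanoyloxy)cyclohex-1-en-1-yl]methyl benzoate
Product: 8 [(3S,4R,6S)-3-(benzoyloxy)-4,6-dihydroxycyclohex-1-en-1-yl]methyl benzoate
Conditions: HCl (0.1 M) in MeOH/CH2Cl2 (4:1), 0 °C to rt
Reagents that add atoms: none
Why: Acid-catalysed transesterification (methanolysis) should remove the acetate and the propanoate much faster than the conjugation-stabilised benzoates and avoids the base-induced benzoyl shift between the cis C3 and C4 oxygens, no stereocenter being touched.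

Step 7
Reactants: 8 [(3S,4R,6S)-3-(benzoyloxy)-4,6-dihydroxycyclohex-1-en-1-yl]methyl benzoate
Product: 9 [(3S,4R)-3-(benzoyloxy)-4-hydroxy-6-oxocyclohex-1-en-1-yl]methyl benzoate
Conditions: MnO2 (activated, 15 equiv), CH2Cl2, rt
Reagents that add atoms: none
Why: Allylic alcohol oxidation with MnO2 is selective for the C6 hydroxyl over the saturated C4 hydroxyl and runs under neutral conditions that should not trigger β-elimination of the enone.

Step 8
Reactants: 9 [(3S,4R)-3-(benzoyloxy)-4-hydroxy-6-oxocyclohex-1-en-1-yl]methyl benzoate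
Product: 10 [(1S,2S,3R,4R)-3-(benzoyloxy)-1,2,4-trihydroxy-6-oxocyclohexyl]methyl benzoate (target)
Conditions: OsO4 (5 mol%), NMO (1.5 equiv), citric acid (1 equiv), t-BuOH/H2O (1:1), rt
Reagents that add atoms: osmium tetroxide, O=[Os](=O)(=O)=O; N-methylmorpholine N-oxide, C[N+]1([O-])CCOCC1; water, O
Why: Upjohn dihydroxylation adds both hydroxyls suprafacially to C1 and C2 from the ring face opposite the allylic C3 benzoate, which should set the cis C1/C2 diol trans to C3–OBz, while citric acid keeps the medium acidic to speed osmate hydrolysis of the electron-poor alkene and to suppress benzoyl migration and β-elimination.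

Compound list
1 | 2-butyne-1,4-diol | OCC#CCO | starting material
2 | but-2-yne-1,4-diyl dibenzoate | O=C(OCC#CCOC(=O)c1ccccc1)c1ccccc1 | intermediate
3 | (2E)-2-formylbut-2-ene-1,4-diyl dibenzoate | O=C/C(COC(=O)c1ccccc1)=C/COC(=O)c1ccccc1 | intermediate
4 | (1E,3Z)-4-acetoxy-3-[(benzoyloxy)methyl]buta-1,3-dien-1-yl benzoate | CC(=O)O/C=C(COC(=O)c1ccccc1)/C=C/OC(=O)c1ccccc1 | intermediate
5 | pent-1-en-3-one (ethyl vinyl ketone) | CCC(=O)C=C | starting material
6 | [(3S,4R,6S)-6-acetoxy-3-(benzoyloxy)-4-propanoylcyclohex-1-en-1-yl]methyl benzoate | CC(=O)O[C@H]1C[C@@H](C(=O)CC)[C@@H](OC(=O)c2ccccc2)C=C1COC(=O)c1ccccc1 | intermediate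
7 | [(3S,4R,6S)-6-acetoxy-3-(benzoyloxy)-4-(propanoyloxy)cyclohex-1-en-1-yl]methyl benzoate | CC(=O)O[C@H]1C[C@@H](OC(=O)CC)[C@@H](OC(=O)c2ccccc2)C=C1COC(=O)c1ccccc1 | intermediate
8 | [(3S,4R,6S)-3-(benzoyloxy)-4,6-dihydroxycyclohex-1-en-1-yl]methyl benzoate | O[C@H]1C[C@@H](O)[C@@H](OC(=O)c2ccccc2)C=C1COC(=O)c1ccccc1 | intermediate
9 | [(3S,4R)-3-(benzoyloxy)-4-hydroxy-6-oxocyclohex-1-en-1-yl]methyl benzoate | O=C1C[C@@H](O)[C@@H](OC(=O)c2ccccc2)C=C1COC(=O)c1ccccc1 | intermediate
10 | [(1S,2S,3R,4R)-3-(benzoyloxy)-1,2,4-trihydroxy-6-oxocyclohexyl]methyl benzoate | O=C(OC[C@@]1(O)C(=O)C[C@@H](O)[C@@H](OC(=O)c2ccccc2)[C@@H]1O)c1ccccc1 | target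

Total step count: 8. Longest linear sequence: 8 steps (1 to 10).

Steps most likely to fail

Step 4. The risk is insufficient discrimination between the two acyloxy-bearing diene termini (para against meta placement of the propanoyl group), together with a cycloaddition too slow to outrun solvolysis of the enol esters. The fallback sets out from 5 and comes back at 9; it leaves the C6 oxygen out of the diene so that the 1-benzoyloxy and 3-alkyl groups direct the same way. Commercial prop-2-yn-1-yl benzoate and vinyl benzoate are joined by enyne cross-metathesis (second-generation Grubbs catalyst, CH2Cl2, 40 °C) to (1E)-3-[(benzoyloxy)methyl]buta-1,3-dien-1-yl benzoate F1. The same amine-catalysed Diels–Alder reaction with 5 should give [(3S,4R)-3-(benzoyloxy)-4-propanoylcyclohex-1-en-1-yl]methyl benzoate F2, and Baeyer–Villiger oxidation with mCPBA should give [(3S,4R)-3-(benzoyloxy)-4-(propanoyloxy)cyclohex-1-en-1-yl]methyl benzoate F3. Allylic oxidation at the ring methylene C6 with SeO2 (cat.) and t-BuOOH should give [(3S,4R,6RS)-3-(benzoyloxy)-6-hydroxy-4-(propanoyloxy)cyclohex-1-en-1-yl]methyl benzoate F4 as a mixture of C6 epimers. HCl in MeOH removes the propanoate to [(3S,4R,6RS)-3-(benzoyloxy)-4,6-dihydroxycyclohex-1-en-1-yl]methyl benzoate F5, and MnO2 oxidation of both epimers converges on 9.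

Step 5. The risk is epoxidation of the C1=C2 alkene competing with a slow oxidation of the open-chain ethyl ketone. The fallback sets out from 6 and comes back at 9; it changes the order so that the peracid meets an electron-poor alkene. HCl in MeOH removes only the acetate of 6 to give [(3S,4R,6S)-3-(benzoyloxy)-6-hydroxy-4-propanoylcyclohex-1-en-1-yl]methyl benzoate F6, which MnO2 oxidises to [(3S,4R)-3-(benzoyloxy)-6-oxo-4-propanoylcyclohex-1-en-1-yl]methyl benzoate F7. In F7 the conjugated alkene and the enone carbonyl are inert to mCPBA, so Baeyer–Villiger oxidation of the saturated ethyl ketone should give [(3S,4R)-3-(benzoyloxy)-6-oxo-4-(propanoyloxy)cyclohex-1-en-1-yl]methyl benzoate F8. HCl in MeOH then cleaves the propanoate to 9.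

Step 2. The risk is over-reduction of the enal and β-acyloxy elimination from the alkenyl–rhodium intermediate of the propargylic diester. The fallback sets out from 2 and comes back at 3; it builds the formyl group stepwise. Syn hydrostannation (Bu3SnH, PdCl2(PPh3)2, THF, 0 °C) gives (2E)-2-(tributylstannyl)but-2-ene-1,4-diyl dibenzoate F9. Iododestannylation (I2, CH2Cl2, 0 °C) gives (2E)-2-iodobut-2-ene-1,4-diyl dibenzoate F10 with retention of geometry. Palladium-catalysed formylation (Pd(PPh3)4, CO, Bu3SnH, THF, 50 °C) then gives 3.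

Further compounds
F1 | step 4 | (1E)-3-[(benzoyloxy)methyl]buta-1,3-dien-1-yl benzoate | C=C(COC(=O)c1ccccc1)/C=C/OC(=O)c1ccccc1
F2 | step 4 | [(3S,4R)-3-(benzoyloxy)-4-propanoylcyclohex-1-en-1-yl]methyl benzoate | C1C[C@@H](C(=O)CC)[C@@H](OC(=O)c2ccccc2)C=C1COC(=O)c1ccccc1
F3 | step 4 | [(3S,4R)-3-(benzoyloxy)-4-(propanoyloxy)cyclohex-1-en-1-yl]methyl benzoate | C1C[C@@H](OC(=O)CC)[C@@H](OC(=O)c2ccccc2)C=C1COC(=O)c1ccccc1
F4 | step 4 | [(3S,4R,6RS)-3-(benzoyloxy)-6-hydroxy-4-(propanoyloxy)cyclohex-1-en-1-yl]methyl benzoate | OC1C[C@@H](OC(=O)CC)[C@@H](OC(=O)c2ccccc2)C=C1COC(=O)c1ccccc1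
F5 | step 4 | [(3S,4R,6RS)-3-(benzoyloxy)-4,6-dihydroxycyclohex-1-en-1-yl]methyl benzoate | OC1C[C@@H](O)[C@@H](OC(=O)c2ccccc2)C=C1COC(=O)c1ccccc1
F6 | step 5 | [(3S,4R,6S)-3-(benzoyloxy)-6-hydroxy-4-propanoylcyclohex-1-en-1-yl]methyl benzoate | O[C@H]1C[C@@H](C(=O)CC)[C@@H](OC(=O)c2ccccc2)C=C1COC(=O)c1ccccc1
F7 | step 5 | [(3S,4R)-3-(benzoyloxy)-6-oxo-4-propanoylcyclohex-1-en-1-yl]methyl benzoate | O=C1C[C@@H](C(=O)CC)[C@@H](OC(=O)c2ccccc2)C=C1COC(=O)c1ccccc1
F8 | step 5 | [(3S,4R)-3-(benzoyloxy)-6-oxo-4-(propanoyloxy)cyclohex-1-en-1-yl]methyl benzoate | O=C1C[C@@H](OC(=O)CC)[C@@H](OC(=O)c2ccccc2)C=C1COC(=O)c1ccccc1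
F9 | step 2 | (2E)-2-(tributylstannyl)but-2-ene-1,4-diyl dibenzoate | CCCC[Sn](CCCC)(CCCC)/C(COC(=O)c1ccccc1)=C/COC(=O)c1ccccc1
F10 | step 2 | (2E)-2-iodobut-2-ene-1,4-diyl dibenzoate | I/C(COC(=O)c1ccccc1)=C/COC(=O)c1ccccc1
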